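## The problem

Target 16 is a 2-arylbenzofuran in which ring A (the benzo ring) carries a hydroxyl at C6 and a 3-methylbut-2-enyl (prenyl) group at C7, and ring B, joined through C1' to C2 of the furan, is a resorcinol with hydroxyls at C3' and C5', prenyl groups at C2' and C6' and hydrogen at C4'. There is no stereocentre and no olefin geometry to set, so the task is one of regiochemistry and functional-group tolerance. The C2–C1' bond lies between two ortho prenyl groups, so forming it, or the furan ring beside it, after the prenyl groups are in place means working at a doubly ortho-substituted carbon. Direct electrophilic prenylation of the parent triphenol would be unselective, because C4' between the ring-B oxygens, C5 of ring A, C3 of the furan and the oxygens all compete with the three wanted carbons. Each prenyl group sits ortho to a free phenol, a pairing that closes to a 2,2-dimethylchroman under acid, and the electron-rich olefins and the resorcinol are open to oxidants and electrophiles; the late steps therefore have to be neutral or basic and non-oxidising, and phenol protecting groups that need acid for removal are unwelcome. A short route is possible because each prenyl-bearing carbon is the ortho neighbour of a phenolic oxygen (C7 of O–C6, C2' of O–C3', C6' of O–C5'), so all three chains can be passed from oxygen to carbon by [3,3] shifts. The one unwanted ortho carbon on ring B, C4', can hold a carboxyl group, which a 2,6-dihydroxybenzoic acid loses as CO2 on warming.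

## Retrosynthesis

**16 back to 14.** A carboxyl group is added at C4' to give acid 15 and its methyl ester 14. This does not simplify the skeleton; it buys regiocontrol for the step before. The forward reaction has to hydrolyse an ester flanked by two hydroxyls and expel CO2 without acid strong enough to cyclise the prenyl phenols, which points to alkaline hydrolysis and a buffered decarboxylation.

**14 back to 13.** The three bonds C7–CH2, C2'–CH2 and C6'–CH2 are cut together, placing each five-carbon unit on the neighbouring oxygen as a 1,1-dimethylallyl ether in 13. The alternatives for these bonds (Friedel–Crafts prenylation, metalation and alkylation, coupling of aryl halides with prenyl metals) each need either protection of three phenols or halogenation of a ring that also offers C3, C5 and C4'. The sigmatropic route needs neither, and it inverts the allyl unit so that the tertiary ether gives the linear prenyl group. Precursor 13 has no C-prenyl group and no crowded biaryl axis. The forward step must run three aromatic Claisen shifts in one heating, keep to C2'/C6' on ring B, choose C7 over C5 on ring A, and leave the ortho-prenyl phenols uncyclised.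

**13 back to 8 and 9.** The three O–C bonds are cut. A tertiary allylic ether cannot be made by displacement on a tertiary allyl halide, which would give linear prenyl ethers. The ethers are therefore traced to the tris(1,1-dimethylpropargyl) ether 12, which is semi-hydrogenated. Ether 12 is unbuilt one ether at a time, in the reverse order of reactivity of the hydroxyls:
- 12 comes from bis-ether 11 and 3-chloro-3-methylbut-1-yne 9 at the last, most crowded ester-flanked hydroxyl;
- 11 comes from mono-ether 10 and 9 at the first ester-chelated hydroxyl;
- 10 comes from triol 8 and 9 at the unchelated C6 hydroxyl.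

Each forward etherification uses about one equivalent of 9 under copper catalysis and can be run under conditions suited to the hydroxyl in question. Triol 8 carries no protecting group.

**8 back to 5 and 6.** The furan ring is opened at O1–C2, giving the ortho-hydroxy diarylalkyne 7, and then at C3–C3a, giving alkyne 5 and 4-iodobenzene-1,3-diol 6. The neighbouring cut at C2–C1' (coupling of a boron-bearing benzofuran fragment with triflate 2) would need a separately prepared and protected ring-A partner. The annulation takes ring A from purchasable 6 and needs no protection. The forward reaction is a Sonogashira coupling followed by 5-endo-dig closure in the same flask, and it has to tolerate four free phenols.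

**5 back to 1.** The aryl–alkyne bond is cut to triflate 2 and ethynyltrimethylsilane 3, with silylalkyne 4 between, and 2 comes from methyl 2,4,6-trihydroxybenzoate 1. The only demand is selective sulfonylation of the one hydroxyl that is para to the ester and not hydrogen-bonded to it.

## Roads not taken

**Alternative 1:** The cut is the furan O1–C2 bond, which leads back to the stilbene 2-[(E)-2-{3,5-bis(methoxymethoxy)-2,6-bis(3-methylbut-2-enyl)phenyl}ethenyl]-5-(methoxymethoxy)-6-(3-methylbut-2-enyl)phenol A2. In the forward step a trivalent iodine oxidant of the diacetoxyiodoarene type oxidises the free phenol of A2, the oxygen bonds to the styryl carbon that carries ring B, and loss of a proton gives 2-[3,5-bis(methoxymethoxy)-2,6-bis(3-methylbut-2-enyl)phenyl]-6-(methoxymethoxy)-7-(3-methylbut-2-enyl)benzofuran A1.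
- Merits: the route follows the likely biogenesis, is convergent, and fixes every prenyl position by construction. On that point it is better than the chosen plan, since no C5-versus-C7 question arises.
- Weak points: the olefination that makes A2 must occur at a benzylic carbon between two ortho prenyl groups. In A2 ring B is twisted out of conjugation, so the styryl carbon is a hindered and poorer partner for the oxidised phenol. The electrophilic oxidant also meets three trisubstituted olefins, one of them ortho to the phenol being oxidised, and can give quinol-type products. A1 still needs three methoxymethyl ethers removed with acid, the condition under which prenyl phenols close to chromans.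
- Comparison: against the fixed regiochemistry of A1 the chosen plan sets a route that moves all three prenyl groups onto carbon in one operation, uses no acid once they exist, and contains no protection or deprotection step.

**Alternative 2:** The cut inserts C3 between the two aryl groups of [3,5-bis(methoxymethoxy)-2,6-bis(3-methylbut-2-enyl)phenyl][2,4-bis(methoxymethoxy)-3-(3-methylbut-2-enyl)phenyl]methanone A4. In the forward step a lithiated silyl diazomethane adds to the carbonyl, Peterson elimination and loss of N2 give an alkylidene carbene, and migration of ring A gives 1-{[3,5-bis(methoxymethoxy)-2,6-bis(3-methylbut-2-enyl)phenyl]ethynyl}-2,4-bis(methoxymethoxy)-3-(3-methylbut-2-enyl)benzene A3.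
- Merits: diaryl ketones are easy to assemble, the one-carbon homologation to diarylalkynes is a known reaction, and prenyl regiochemistry is again settled beforehand. In that one respect it is ahead of the chosen plan.
- Weak points: the carbonyl of A4 has three ortho substituents, so addition of a bulky nucleophile should be slow. The carbene lies next to two prenyl olefins and their allylic C–H bonds, which can trap it before the aryl shift. A3 is not yet a benzofuran: only the oxygen ortho to the alkyne must be freed from among four like ethers, so in practice all are removed with acid before cyclisation, again in the presence of prenyl groups.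
- Comparison: the chosen plan has to justify its reliance on Claisen regioselectivity at ring A; in return it avoids the hindered carbonyl, the carbene and every acid-labile protecting group.

**Alternative 3:** The cut takes ring B apart at C1'–C6' and C4'–C5'. The precursors are methyl 4-(methoxymethoxy)-6-[6-(methoxymethoxy)-7-(3-methylbut-2-enyl)benzofuran-2-yl]-5-(3-methylbut-2-enyl)-2-oxo-2H-pyran-3-carboxylate A6 and triisopropyl[(5-methylhex-4-en-1-yn-1-yl)oxy]silane A7. In the forward step heating brings about a [4+2] cycloaddition, and loss of CO2 from the adduct gives methyl 2-(methoxymethoxy)-4-[6-(methoxymethoxy)-7-(3-methylbut-2-enyl)benzofuran-2-yl]-3,5-bis(3-methylbut-2-enyl)-6-(triisopropylsilyloxy)benzoate A5.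
- Merits: the hexasubstituted ring B is assembled with regiochemistry set by the polarity of the two partners, and the C4' ester is already in place. This is more secure for ring B than two sigmatropic shifts into crowded positions.
- Weak points: A6 is a fully substituted pyrone that already carries the prenylated benzofuran, so its preparation would be longer than the whole chosen route. Its 4-alkoxy group and full substitution make it a sluggish diene, and the temperature needed invites rearrangement of A7 to a silyl ketene. The ring-A prenyl group must be introduced separately. A5 then needs acid for two ethers, fluoride for the silyl ether, and the same hydrolysis and decarboxylation as the chosen route.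
- Comparison: the chosen plan has to accept an untested triple shift; what it offers in return is a precursor made in eight steps from purchasable arenes and an endgame free of acid.

Key step: step 9

Assumption: 4-iodobenzene-1,3-diol 6, ethynyltrimethylsilane 3 and 3-chloro-3-methylbut-1-yne 9 are taken as purchasable beside methyl 2,4,6-trihydroxybenzoate 1, and the three hydroxyls of triol 8 are etherified in three separate operations, each with about one equivalent of 9.

## Route

Step 1
Reactants: 1 methyl 2,4,6-trihydroxybenzoate
Product: 2 methyl 2,6-dihydroxy-4-(trifluoromethylsulfonyloxy)benzoate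
Conditions: PhNTf2 (1.0 equiv), Et3N (1.1 equiv), DMF, 0 °C to rt
Reagents that add atoms: N-phenylbis(trifluoromethanesulfonimide), O=S(=O)(N(c1ccccc1)S(=O)(=O)C(F)(F)F)C(F)(F)F
Why: Chemoselective O-sulfonylation: the C4 hydroxyl is para to the ester, not chelated and the most acidic, so one equivalent of base and a mild triflyl donor should mark it while the two ester-chelated hydroxyls stay free, as in selective 4-O-functionalisation of 2,4-dihydroxyaryl carbonyl compounds.

Step 2
Reactants: 2 methyl 2,6-dihydroxy-4-(trifluoromethylsulfonyloxy)benzoate; 3 ethynyltrimethylsilane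
Product: 4 methyl 2,6-dihydroxy-4-[(trimethylsilyl)ethynyl]benzoate
Conditions: PdCl2(PPh3)2 (3 mol%), CuI (5 mol%), Et3N, DMF, 60 °C, Ar
Reagents that add atoms: none
Why: Sonogashira coupling of an aryl triflate activated by the para ester; the hydroxyls are meta to the reacting carbon, so they neither slow oxidative addition by conjugation nor add to the new alkyne.

Step 3
Reactants: 4 methyl 2,6-dihydroxy-4-[(trimethylsilyl)ethynyl]benzoate
Product: 5 methyl 4-ethynyl-2,6-dihydroxybenzoate
Conditions: K2CO3, MeOH, rt
Reagents that add atoms: none
Why: Methanolytic protodesilylation of an alkynylsilane; exchange of the methyl ester with methanol is degenerate and the phenols are merely deprotonated reversibly.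

Step 4
Reactants: 5 methyl 4-ethynyl-2,6-dihydroxybenzoate; 6 4-iodobenzene-1,3-diol
Product: 8 methyl 2,6-dihydroxy-4-(6-hydroxybenzofuran-2-yl)benzoate, via methyl 4-[(2,4-dihydroxyphenyl)ethynyl]-2,6-dihydroxybenzoate 7 (not isolated)
Conditions: PdCl2(PPh3)2 (5 mol%), CuI (10 mol%), Et3N, DMF, rt then 80 °C, Ar
Reagents that add atoms: none
Why: Sonogashira coupling of the aryl iodide followed by 5-endo-dig addition of the ortho hydroxyl to the metal-activated alkyne, the standard one-pot route from 2-iodophenols to 2-arylbenzofurans; the hydroxyl para to iodine ends up at C6 of the benzofuran.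

Step 5
Reactants: 8 methyl 2,6-dihydroxy-4-(6-hydroxybenzofuran-2-yl)benzoate; 9 3-chloro-3-methylbut-1-yne
Product: 10 methyl 2,6-dihydroxy-4-[6-(2-methylbut-3-yn-2-yloxy)benzofuran-2-yl]benzoate
Conditions: 9 (1.1 equiv), DBU (1.2 equiv), CuCl2·2H2O (1 mol%), MeCN, −5 to 0 °C
Reagents that add atoms: none
Why: Copper-catalysed propargylic etherification, in which phenoxide captures a copper-bound acetylide/allenylidene species at the tertiary carbon and so gives the tertiary aryl ether that direct displacement cannot; with about one equivalent of chloride at low temperature the unchelated, unhindered C6 hydroxyl should react ahead of the two ester-chelated ones, as in the selective 4-O-alkylation of 2,4-dihydroxyaryl carbonyl compounds.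

Step 6
Reactants: 10 methyl 2,6-dihydroxy-4-[6-(2-methylbut-3-yn-2-yloxy)benzofuran-2-yl]benzoate; 9 3-chloro-3-methylbut-1-yne
Product: 11 methyl 2-hydroxy-6-(2-methylbut-3-yn-2-yloxy)-4-[6-(2-methylbut-3-yn-2-yloxy)benzofuran-2-yl]benzoate
Conditions: 9 (1.1 equiv, slow addition), DBU (1.3 equiv), CuCl2·2H2O (2 mol%), MeCN, 0 °C to rt
Reagents that add atoms: none
Why: The same copper-catalysed propargylic etherification at one of the two equivalent ester-chelated hydroxyls; limiting the chloride should favour the mono-ether because the first tertiary ether crowds the ester and the remaining hydroxyl, recovered 10 can be resubmitted, and any doubly etherified material is compound 12 of the next step, so nothing leaves the route.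

Step 7
Reactants: 11 methyl 2-hydroxy-6-(2-methylbut-3-yn-2-yloxy)-4-[6-(2-methylbut-3-yn-2-yloxy)benzofuran-2-yl]benzoate; 9 3-chloro-3-methylbut-1-yne
Product: 12 methyl 2,6-bis(2-methylbut-3-yn-2-yloxy)-4-[6-(2-methylbut-3-yn-2-yloxy)benzofuran-2-yl]benzoate
Conditions: 9 (3 equiv, in portions), DBU (3 equiv), CuCl2·2H2O (5 mol%), MeCN, rt to 40 °C
Reagents that add atoms: none
Why: Third copper-catalysed propargylic etherification, at the last and most crowded hydroxyl; the reaction is O-selective and is used on phenols that bear an ortho carbonyl group, though such phenols react more slowly, so this stage is driven with excess chloride and base.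

Step 8
Reactants: 12 methyl 2,6-bis(2-methylbut-3-yn-2-yloxy)-4-[6-(2-methylbut-3-yn-2-yloxy)benzofuran-2-yl]benzoate
Product: 13 methyl 2,6-bis(2-methylbut-3-en-2-yloxy)-4-[6-(2-methylbut-3-en-2-yloxy)benzofuran-2-yl]benzoate
Conditions: H2 (1 atm), Pd on CaCO3 poisoned with Pb(OAc)2 (Lindlar catalyst), quinoline, EtOAc, rt
Reagents that add atoms: none
Why: Lindlar semi-hydrogenation of three terminal alkynes; the poisoned catalyst should stop at the alkene and leave the furan C2=C3 bond and the allylic C–O bonds intact, which is the usual way from 1,1-dimethylpropargyl to 1,1-dimethylallyl aryl ethers.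

Step 9
Reactants: 13 methyl 2,6-bis(2-methylbut-3-en-2-yloxy)-4-[6-(2-methylbut-3-en-2-yloxy)benzofuran-2-yl]benzoate
Product: 14 methyl 2,6-dihydroxy-4-[6-hydroxy-7-(3-methylbut-2-enyl)benzofuran-2-yl]-3,5-bis(3-methylbut-2-enyl)benzoate
Conditions: PhNEt2 (degassed), 130 °C, Ar
Reagents that add atoms: none
Why: Each 1,1-dimethylallyl aryl ether should undergo a concerted [3,3] sigmatropic shift through a chair transition state in which the terminal CH2 bonds to the hydrogen-bearing ortho carbon, and the cyclohexadienone so formed enolises to the phenol; the closest known reaction is the aromatic Claisen rearrangement of tertiary allyl aryl ethers to ortho-prenyl phenols, here asked to occur three times in one substrate. No ring closes and no stereocentre forms; the allyl inversion inherent in the shift turns each branched ether into the linear 3-methylbut-2-enyl chain and forms the C7–CH2, C2'–CH2 and C6'–CH2 bonds. On ring B the ester occupies C4', so each ether has only one hydrogen-bearing ortho carbon (C2' or C6'); a shift to the ester-bearing carbon would give a dienone that cannot enolise and whose only onward path, a Cope shift to the para carbon, would have to form a bond at the hindered CMe2 terminus, so it should mainly revert to the ether. On ring A the C6–C7 bond has more double-bond character than C5–C6, as in 2-naphthyl and 7-oxycoumarin allyl ethers, which send the allyl group to the carbon next to the ring fusion, so C7 should be preferred over C5. Tertiary ethers rearrange at moderate temperature, and crowding next to the ester should lower the barrier further. The basic solvent buffers the liberated phenols, so acid-catalysed closure of an ortho-prenyl phenol to a chroman should be suppressed, and each ring-B phenol is tied up by a hydrogen bond to the ester as soon as it forms.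

Step 10
Reactants: 14 methyl 2,6-dihydroxy-4-[6-hydroxy-7-(3-methylbut-2-enyl)benzofuran-2-yl]-3,5-bis(3-methylbut-2-enyl)benzoate
Product: 16 5-[6-hydroxy-7-(3-methylbut-2-enyl)benzofuran-2-yl]-4,6-bis(3-methylbut-2-enyl)benzene-1,3-diol, via 2,6-dihydroxy-4-[6-hydroxy-7-(3-methylbut-2-enyl)benzofuran-2-yl]-3,5-bis(3-methylbut-2-enyl)benzoic acid 15 (not isolated)
Conditions: KOH, MeOH/H2O (degassed), reflux, Ar; AcOH to pH 6, 0 °C; crude acid, pyridine, 100 °C
Reagents that add atoms: none
Why: Saponification followed by protodecarboxylation of a 2,6-dihydroxybenzoic acid (ipso protonation at the carbon between two hydroxyls, then loss of CO2), the classical removal of a carboxyl blocking group from a resorcinol; the alkaline and then amine-buffered medium should keep the ortho-prenyl phenols from cyclising, and exclusion of air protects the phenolates.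

## Compound list

1 | methyl 2,4,6-trihydroxybenzoate | COC(=O)c1c(O)cc(O)cc1O | starting material
2 | methyl 2,6-dihydroxy-4-(trifluoromethylsulfonyloxy)benzoate | COC(=O)c1c(O)cc(OS(=O)(=O)C(F)(F)F)cc1O | intermediate
3 | ethynyltrimethylsilane | C#C[Si](C)(C)C | starting material
4 | methyl 2,6-dihydroxy-4-[(trimethylsilyl)ethynyl]benzoate | COC(=O)c1c(O)cc(C#C[Si](C)(C)C)cc1O | intermediate
5 | methyl 4-ethynyl-2,6-dihydroxybenzoate | COC(=O)c1c(O)cc(C#C)cc1O | intermediate
6 | 4-iodobenzene-1,3-diol | Oc1ccc(I)c(O)c1 | starting material
7 | methyl 4-[(2,4-dihydroxyphenyl)ethynyl]-2,6-dihydroxybenzoate (not isolated) | COC(=O)c1c(O)cc(C#Cc2ccc(O)cc2O)cc1O | intermediate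
8 | methyl 2,6-dihydroxy-4-(6-hydroxybenzofuran-2-yl)benzoate | COC(=O)c1c(O)cc(-c2cc3ccc(O)cc3o2)cc1O | intermediate
9 | 3-chloro-3-methylbut-1-yne | CC(C)(Cl)C#C | starting material
10 | methyl 2,6-dihydroxy-4-[6-(2-methylbut-3-yn-2-yloxy)benzofuran-2-yl]benzoate | COC(=O)c1c(O)cc(-c2cc3ccc(OC(C)(C)C#C)cc3o2)cc1O | intermediate
11 | methyl 2-hydroxy-6-(2-methylbut-3-yn-2-yloxy)-4-[6-(2-methylbut-3-yn-2-yloxy)benzofuran-2-yl]benzoate | COC(=O)c1c(O)cc(-c2cc3ccc(OC(C)(C)C#C)cc3o2)cc1OC(C)(C)C#C | intermediate
12 | methyl 2,6-bis(2-methylbut-3-yn-2-yloxy)-4-[6-(2-methylbut-3-yn-2-yloxy)benzofuran-2-yl]benzoate | COC(=O)c1c(OC(C)(C)C#C)cc(-c2cc3ccc(OC(C)(C)C#C)cc3o2)cc1OC(C)(C)C#C | intermediate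
13 | methyl 2,6-bis(2-methylbut-3-en-2-yloxy)-4-[6-(2-methylbut-3-en-2-yloxy)benzofuran-2-yl]benzoate | COC(=O)c1c(OC(C)(C)C=C)cc(-c2cc3ccc(OC(C)(C)C=C)cc3o2)cc1OC(C)(C)C=C | intermediate
14 | methyl 2,6-dihydroxy-4-[6-hydroxy-7-(3-methylbut-2-enyl)benzofuran-2-yl]-3,5-bis(3-methylbut-2-enyl)benzoate | COC(=O)c1c(O)c(CC=C(C)C)c(-c2cc3ccc(O)c(CC=C(C)C)c3o2)c(CC=C(C)C)c1O | intermediate
15 | 2,6-dihydroxy-4-[6-hydroxy-7-(3-methylbut-2-enyl)benzofuran-2-yl]-3,5-bis(3-methylbut-2-enyl)benzoic acid (not isolated) | OC(=O)c1c(O)c(CC=C(C)C)c(-c2cc3ccc(O)c(CC=C(C)C)c3o2)c(CC=C(C)C)c1O | intermediate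
16 | 5-[6-hydroxy-7-(3-methylbut-2-enyl)benzofuran-2-yl]-4,6-bis(3-methylbut-2-enyl)benzene-1,3-diol | CC(C)=CCc1c(O)cc(O)c(CC=C(C)C)c1-c1cc2ccc(O)c(CC=C(C)C)c2o1 | target

## Step count and risks

Total step count: 10. Longest linear sequence: 10 steps (1 → 2 → 4 → 5 → 8 → 10 → 11 → 12 → 13 → 14 → 16).

**Step 9 (key step).** Three things are most likely to go wrong:
- heterolytic loss of a tertiary allyl group from the ester-flanked ethers, whose phenoxides are good leaving groups, so that isoprene is lost instead of migrating;
- partial delivery of the ring-A chain to C5 instead of C7;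
- later closure of an ortho-prenyl phenol onto its own double bond if the medium turns acidic, or an incomplete third shift.

The fallback leaves the [3,3] route and sets out from triol 8. Alkylation with 1-bromo-3-methylbut-2-ene and K2CO3 in DMF should give methyl 2,6-bis(3-methylbut-2-enyloxy)-4-[6-(3-methylbut-2-enyloxy)benzofuran-2-yl]benzoate F1. Treatment of F1 with montmorillonite K10 in CH2Cl2 at 0 °C to rt should bring about the known clay-promoted [1,3] shift of aryl prenyl ethers to ortho-prenyl phenols. On ring B both the free ortho and the para carbon of each oxygen are the wanted C2'/C6'; on ring A the C5/C7 question remains and would be settled by separation. The route is rejoined at 14.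

**Step 7.** The last hydroxyl is hydrogen-bonded to the ester and very crowded once the neighbouring tertiary ether is in place, so etherification may stall while base-induced decomposition of chloride 9 goes on. The fallback sets out from triol 8 and bypasses 10, 11, 12 and the hydrogenation of step 8. 2-Methylbut-3-en-2-ol is deprotonated with n-BuLi in THF and acylated with isobutyl chloroformate to give 2-methylbut-3-en-2-yl 2-methylpropyl carbonate F2. Triol 8 is then O-allylated three times with F2 and Pd(PPh3)4 (zerovalent palladium) in THF, a known way to put 1,1-dimethylallyl groups on phenols through attack at the substituted end of the allyl–palladium intermediate. The route is rejoined at 13.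

**Step 4.** With four free phenols present, copper-mediated homocoupling of alkyne 5 may outrun the cross-coupling, and the ring closure of 7 may stay incomplete. The fallback cuts the C2–C1' bond instead; it sets out from triflate 2 and returns at 8.
- Benzofuran-6-ol is silylated (TBSCl, imidazole, DMF) to tert-butyl(benzofuran-6-yloxy)dimethylsilane F3.
- F3 is lithiated at C2 (n-BuLi, THF, −78 °C) and quenched with 2-isopropoxy-4,4,5,5-tetramethyl-1,3,2-dioxaborolane to give tert-butyldimethyl{[2-(4,4,5,5-tetramethyl-1,3,2-dioxaborolan-2-yl)benzofuran-6-yl]oxy}silane F4.
- Suzuki–Miyaura coupling of F4 with 2 (PdCl2(dppf), K3PO4, dioxane/H2O, 80 °C) should give methyl 4-[6-(tert-butyldimethylsilyloxy)benzofuran-2-yl]-2,6-dihydroxybenzoate F5.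
- Bu4NF in THF converts F5 into 8.

**Step 10.** Hydrolysis of the doubly ortho-substituted ester may be slow, and decarboxylation of 15 may need temperatures at which acid 15 itself (a strong carboxylic acid) starts to promote closure of a phenol onto a prenyl double bond; the electron-rich phenolate may also be oxidised if air enters. The fallback removes the ester by a different mechanism and makes no new isolated compound. It sets out from 14, which is heated with LiCl in wet DMF at about 140 °C (Krapcho-type dealkoxycarbonylation). Chloride attacks the ester methyl group, and the lithium carboxylate, a vinylogous β-keto acid salt, loses CO2 in the same near-neutral medium. The route is rejoined at 16.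

## Further compounds

F1 | step 9 | methyl 2,6-bis(3-methylbut-2-enyloxy)-4-[6-(3-methylbut-2-enyloxy)benzofuran-2-yl]benzoate | COC(=O)c1c(OCC=C(C)C)cc(-c2cc3ccc(OCC=C(C)C)cc3o2)cc1OCC=C(C)C
F2 | step 7 | 2-methylbut-3-en-2-yl 2-methylpropyl carbonate | CC(C)COC(=O)OC(C)(C)C=C
F3 | step 4 | tert-butyl(benzofuran-6-yloxy)dimethylsilane | CC(C)(C)[Si](C)(C)Oc1ccc2ccoc2c1
F4 | step 4 | tert-butyldimethyl{[2-(4,4,5,5-tetramethyl-1,3,2-dioxaborolan-2-yl)benzofuran-6-yl]oxy}silane | CC(C)(C)[Si](C)(C)Oc1ccc2cc(B3OC(C)(C)C(C)(C)O3)oc2c1
F5 | step 4 | methyl 4-[6-(tert-butyldimethylsilyloxy)benzofuran-2-yl]-2,6-dihydroxybenzoate | COC(=O)c1c(O)cc(-c2cc3ccc(O[Si](C)(C)C(C)(C)C)cc3o2)cc1O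
F0 | step 10 | none | none
A1 | alternative 1 | 2-[3,5-bis(methoxymethoxy)-2,6-bis(3-methylbut-2-enyl)phenyl]-6-(methoxymethoxy)-7-(3-methylbut-2-enyl)benzofuran | COCOc1ccc2cc(-c3c(CC=C(C)C)c(OCOC)cc(OCOC)c3CC=C(C)C)oc2c1CC=C(C)C
A2 | alternative 1 | 2-[(E)-2-{3,5-bis(methoxymethoxy)-2,6-bis(3-methylbut-2-enyl)phenyl}ethenyl]-5-(methoxymethoxy)-6-(3-methylbut-2-enyl)phenol | COCOc1ccc(/C=C/c2c(CC=C(C)C)c(OCOC)cc(OCOC)c2CC=C(C)C)c(O)c1CC=C(C)C
A3 | alternative 2 | 1-{[3,5-bis(methoxymethoxy)-2,6-bis(3-methylbut-2-enyl)phenyl]ethynyl}-2,4-bis(methoxymethoxy)-3-(3-methylbut-2-enyl)benzene | COCOc1ccc(C#Cc2c(CC=C(C)C)c(OCOC)cc(OCOC)c2CC=C(C)C)c(OCOC)c1CC=C(C)C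
A4 | alternative 2 | [3,5-bis(methoxymethoxy)-2,6-bis(3-methylbut-2-enyl)phenyl][2,4-bis(methoxymethoxy)-3-(3-methylbut-2-enyl)phenyl]methanone | COCOc1ccc(C(=O)c2c(CC=C(C)C)c(OCOC)cc(OCOC)c2CC=C(C)C)c(OCOC)c1CC=C(C)C
A5 | alternative 3 | methyl 2-(methoxymethoxy)-4-[6-(methoxymethoxy)-7-(3-methylbut-2-enyl)benzofuran-2-yl]-3,5-bis(3-methylbut-2-enyl)-6-(triisopropylsilyloxy)benzoate | COC(=O)c1c(OCOC)c(CC=C(C)C)c(-c2cc3ccc(OCOC)c(CC=C(C)C)c3o2)c(CC=C(C)C)c1O[Si](C(C)C)(C(C)C)C(C)C
A6 | alternative 3 | methyl 4-(methoxymethoxy)-6-[6-(methoxymethoxy)-7-(3-methylbut-2-enyl)benzofuran-2-yl]-5-(3-methylbut-2-enyl)-2-oxo-2H-pyran-3-carboxylate | COC(=O)C1=C(OCOC)C(CC=C(C)C)=C(c2cc3ccc(OCOC)c(CC=C(C)C)c3o2)OC1=O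
A7 | alternative 3 | triisopropyl[(5-methylhex-4-en-1-yn-1-yl)oxy]silane | CC(C)=CCC#CO[Si](C(C)C)(C(C)C)C(C)C
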